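**Retrosynthetic overview**
1. The ArCH2–pyranone bridge is cut at the aryl–CH2 bond: Michael addition of the acylphloroglucinol ring to a 3-methylene-pyran-2,4-dione, released from a pyranone Mannich base (bridge carbon from Eschenmoser's salt).
2. The 4-hydroxy-2-pyranone is the only ring built: lactonisation of methyl 4-methyl-3,5-dioxoheptanoate, made by Claisen-type acylation of the methyl 3-oxopentanoate dianion with a propanoyl Weinreb amide.
3. The aryl ketone comes from ortho-lithiation of bis-MOM-protected 5-methoxyresorcinol (benzene ring purchased) and acylation with the (R)-2-methylbutanoyl Weinreb amide, then MOM removal.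
4. The stereocentre is set by Evans methylation of the N-butanoyl derivative of (R)-4-benzyloxazolidinone.
5. Ring order: benzene ring bought, pyranone ring closed (step 9), fragments joined last (step 11).

Assumption: the [C@H] descriptor in the given SMILES corresponds to the (R)-2-methylbutanoyl group (CIP order C=O > ethyl > methyl > H), and the route is built for that enantiomer.

**Route**

Step 1
Reactants: 1 (4R)-4-benzyl-1,3-oxazolidin-2-one; 2 butanoyl chloride
Product: 4 (4R)-4-benzyl-3-butanoyl-1,3-oxazolidin-2-one, via N-lithio oxazolidinone 3 (not isolated)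
Conditions: n-BuLi (1.05 eq), THF, −78 °C; then 2, −78 → 0 °C
Reagents that add atoms: none
Why: N-acylation of the lithiated oxazolidinone with an acid chloride (nucleophilic acyl substitution) is the standard, high-yielding preparation of Evans imides.

Step 2
Reactants: 4 (4R)-4-benzyl-3-butanoyl-1,3-oxazolidin-2-one
Product: 6 (4R)-4-benzyl-3-[(2R)-2-methylbutanoyl]-1,3-oxazolidin-2-one, via sodium Z-enolate 5 (not isolated)
Conditions: NaHMDS (1.1 eq), THF, −78 °C; MeI (4 eq), −78 °C; chromatography to a single diastereomer
Reagents that add atoms: iodomethane, CI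
Why: Evans asymmetric alkylation, in which the chelated Z-enolate is methylated on the face opposite the C4 benzyl group, so the (R)-auxiliary gives the (2R)-2-methylbutanoyl centre (dr about 10:1, minor isomer removed by chromatography).

Step 3
Reactants: 6 (4R)-4-benzyl-3-[(2R)-2-methylbutanoyl]-1,3-oxazolidin-2-one
Product: 8 (2R)-2-methylbutanoic acid, via peroxy acid 7 (not isolated)
Conditions: LiOH·H2O (2 eq), 30% H2O2 (4 eq), THF/H2O 3:1, 0 °C; aq. Na2SO3; extract auxiliary 1; HCl to pH 2; careful concentration (volatile acid)
Reagents that add atoms: hydrogen peroxide (as LiOOH), OO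
Why: Evans LiOOH auxiliary cleavage, in which hydroperoxide attacks the exocyclic imide carbonyl selectively without epimerising the α-centre, and sulfite reduces the peracid to the acid.

Step 4
Reactants: 8 (2R)-2-methylbutanoic acid
Product: 10 (2R)-N-methoxy-N,2-dimethylbutanamide, via acyl imidazole 9 (not isolated)
Conditions: CDI (1.1 eq), CH2Cl2, 0 °C → rt; then MeNHOMe·HCl (1.2 eq), rt
Reagents that add atoms: N,O-dimethylhydroxylamine hydrochloride, CNOC.Cl
Why: Weinreb amide formation through the acyl imidazole is a mild coupling without strong base that does not epimerise a simple α-branched acid.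

Step 5
Reactants: 11 5-methoxybenzene-1,3-diol
Product: 12 1-methoxy-3,5-bis(methoxymethoxy)benzene
Conditions: MOMCl (2.5 eq), i-Pr2NEt (3 eq), CH2Cl2, 0 °C → rt
Reagents that add atoms: chloromethyl methyl ether, COCCl
Why: Williamson-type O-alkylation of both phenols protects them and installs two strong ortho-directing groups.

Step 6
Reactants: 12 1-methoxy-3,5-bis(methoxymethoxy)benzene; 10 (2R)-N-methoxy-N,2-dimethylbutanamide
Product: 14 (2R)-1-[4-methoxy-2,6-bis(methoxymethoxy)phenyl]-2-methylbutan-1-one, via aryllithium 13 (not isolated)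
Conditions: 12 (1.2 eq), n-BuLi (1.2 eq), TMEDA, THF, 0 °C, 1 h; then 10, −78 → 0 °C; sat. aq. NH4Cl
Reagents that add atoms: none
Why: Directed ortho-metalation takes place between the two chelating OMOM groups (stronger directors than OMe), and the aryllithium adds once to the Weinreb amide through a stable chelate that gives the ketone only on work-up (Weinreb ketone synthesis), leaving the α-centre untouched.

Step 7
Reactants: 14 (2R)-1-[4-methoxy-2,6-bis(methoxymethoxy)phenyl]-2-methylbutan-1-one
Product: 15 (2R)-1-(2,6-dihydroxy-4-methoxyphenyl)-2-methylbutan-1-one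
Conditions: 2 M HCl, MeOH, rt; ee checked by chiral HPLC
Reagents that add atoms: none
Why: Acid-catalysed acetal cleavage (MOM deprotection by transacetalisation to methanol) frees both phenols under conditions too mild to enolise the hindered di-ortho-substituted aryl ketone.

Step 8
Reactants: 16 methyl 3-oxopentanoate; 17 N-methoxy-N-methylpropanamide
Product: 19 methyl 4-methyl-3,5-dioxoheptanoate, via ester dianion 18 (not isolated)
Conditions: NaH (1.1 eq), THF, 0 °C; n-BuLi (1.05 eq), 0 °C; then 17, 0 °C → rt; 1 M HCl
Reagents that add atoms: none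
Why: Claisen-type C-acylation of the Huckin–Weiler dianion at its more reactive γ-carbon stops at the stable Weinreb tetrahedral adduct, which prevents over-addition (the C4 centre of 19 is an enolisable mixture that becomes sp2 in step 9).

Step 9
Reactants: 19 methyl 4-methyl-3,5-dioxoheptanoate
Product: 20 6-ethyl-4-hydroxy-5-methyl-2H-pyran-2-one
Conditions: DBU (1.5 eq), toluene, 80 °C; then 1 M HCl
Reagents that add atoms: none
Why: Base-promoted enolisation of the C5 ketone and intramolecular O-acylation by the methyl ester (lactonisation of a 3,5-diketo ester) closes the stabilised 4-hydroxy-2-pyranone ring irreversibly.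

Step 10
Reactants: 20 6-ethyl-4-hydroxy-5-methyl-2H-pyran-2-one
Product: 21 3-[(dimethylamino)methyl]-6-ethyl-4-hydroxy-5-methyl-2H-pyran-2-one hydroiodide
Conditions: Me2N+=CH2 I− (1.05 eq), MeCN, rt; precipitation with Et2O
Reagents that add atoms: Eschenmoser's salt (N,N-dimethylmethyleneiminium iodide), C=[N+](C)C.[I-]
Why: Mannich reaction of the only nucleophilic carbon (C3 of the cyclic β-keto-lactone enol) with a preformed iminium ion is a pure addition, and isolating the product as its ammonium salt keeps it from eliminating prematurely.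

Step 11
Reactants: 21 3-[(dimethylamino)methyl]-6-ethyl-4-hydroxy-5-methyl-2H-pyran-2-one hydroiodide; 15 (2R)-1-(2,6-dihydroxy-4-methoxyphenyl)-2-methylbutan-1-one
Product: 23 3-{[2,4-dihydroxy-6-methoxy-3-[(2R)-2-methylbutanoyl]phenyl]methyl}-6-ethyl-4-hydroxy-5-methyl-2H-pyran-2-one, via methylene pyrandione 22 (not isolated)
Conditions: 15 (1.5 eq, excess recovered), MeCN, 60 °C
Reagents that add atoms: none
Why: Thermal loss of dimethylamine from the Mannich base gives the strongly electrophilic 3-methylene-pyran-2,4-dione, which is trapped in an intermolecular Michael addition by one of the two equivalent, doubly activated ring carbons of 15 and rearomatises to the target without creating or disturbing any stereocentre.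

**Compound list**
1 | (4R)-4-benzyl-1,3-oxazolidin-2-one | O=C1N[C@H](Cc2ccccc2)CO1 | starting material
2 | butanoyl chloride | CCCC(Cl)=O | starting material
3 | lithium salt of 1 (N-lithio oxazolidinone) | [Li]N1[C@H](Cc2ccccc2)COC1=O | intermediate
4 | (4R)-4-benzyl-3-butanoyl-1,3-oxazolidin-2-one | CCCC(=O)N1[C@H](Cc2ccccc2)COC1=O | intermediate
5 | sodium (Z)-enolate of 4 | CC/C=C(\O[Na])N1[C@H](Cc2ccccc2)COC1=O | intermediate
6 | (4R)-4-benzyl-3-[(2R)-2-methylbutanoyl]-1,3-oxazolidin-2-one | CC[C@@H](C)C(=O)N1[C@H](Cc2ccccc2)COC1=O | intermediate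
7 | (2R)-2-methylbutaneperoxoic acid | CC[C@@H](C)C(=O)OO | intermediate
8 | (2R)-2-methylbutanoic acid | CC[C@@H](C)C(=O)O | intermediate
9 | (2R)-1-(1H-imidazol-1-yl)-2-methylbutan-1-one | CC[C@@H](C)C(=O)n1ccnc1 | intermediate
10 | (2R)-N-methoxy-N,2-dimethylbutanamide | CC[C@@H](C)C(=O)N(C)OC | intermediate
11 | 5-methoxybenzene-1,3-diol | COc1cc(O)cc(O)c1 | starting material
12 | 1-methoxy-3,5-bis(methoxymethoxy)benzene | COCOc1cc(OC)cc(OCOC)c1 | intermediate
13 | [4-methoxy-2,6-bis(methoxymethoxy)phenyl]lithium | [Li]c1c(OCOC)cc(OC)cc1OCOC | intermediate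
14 | (2R)-1-[4-methoxy-2,6-bis(methoxymethoxy)phenyl]-2-methylbutan-1-one | CC[C@@H](C)C(=O)c1c(OCOC)cc(OC)cc1OCOC | intermediate
15 | (2R)-1-(2,6-dihydroxy-4-methoxyphenyl)-2-methylbutan-1-one | CC[C@@H](C)C(=O)c1c(O)cc(OC)cc1O | intermediate
16 | methyl 3-oxopentanoate | CCC(=O)CC(=O)OC | starting material
17 | N-methoxy-N-methylpropanamide | CCC(=O)N(C)OC | starting material
18 | sodium lithium dianion of 16 | [Na+].[Li+].C[CH-]C(=O)[CH-]C(=O)OC | intermediate
19 | methyl 4-methyl-3,5-dioxoheptanoate | CCC(=O)C(C)C(=O)CC(=O)OC | intermediate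
20 | 6-ethyl-4-hydroxy-5-methyl-2H-pyran-2-one | CCc1oc(=O)cc(O)c1C | intermediate
21 | 3-[(dimethylamino)methyl]-6-ethyl-4-hydroxy-5-methyl-2H-pyran-2-one hydroiodide | CCc1oc(=O)c(CN(C)C)c(O)c1C.I | intermediate
22 | 6-ethyl-5-methyl-3-methylidene-2H-pyran-2,4(3H)-dione | CCC1=C(C)C(=O)C(=C)C(=O)O1 | intermediate
23 | 3-{[2,4-dihydroxy-6-methoxy-3-[(2R)-2-methylbutanoyl]phenyl]methyl}-6-ethyl-4-hydroxy-5-methyl-2H-pyran-2-one | CCc1oc(=O)c(Cc2c(OC)cc(O)c(C(=O)[C@H](C)CC)c2O)c(O)c1C | target

**Totals**
Total step count: 11.
Longest linear sequence: 7 steps (1, 2, 3, 4, 6, 7, 11). The arene branch (5, 6, 7, 11) and the pyranone branch (8, 9, 10, 11) are four steps each.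

**Three steps most likely to fail, with fallbacks**

Step 6 (ortho-lithiation and Weinreb acylation). The risks are incomplete regioselectivity of lithiation (between OMOM and OMe instead of between the two OMOM groups) and slow addition of the hindered aryllithium to the α-branched amide. The fallback sets out from 8 and comes back at 15, replacing steps 4–7 by electrophilic aromatic acylation. Acid 8 is converted with oxalyl chloride and catalytic DMF in CH2Cl2 at 0 °C into (2R)-2-methylbutanoyl chloride F1. F1 acylates commercial phloroglucinol (benzene-1,3,5-triol; its symmetry removes the regiochemical question) under Friedel–Crafts conditions (AlCl3, CH2Cl2/PhNO2, 0 °C → rt) to give (2R)-2-methyl-1-(2,4,6-trihydroxyphenyl)butan-1-one F2. The 4-OH of F2 is the only hydroxyl not hydrogen-bonded to the ketone and is the most acidic, so it is methylated selectively with Me2SO4 (1.0 eq) and K2CO3 in acetone at rt, giving 15. The ee is checked by chiral HPLC because the Lewis-acid step is the point where erosion could occur.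

Step 8 (dianion acylation). The risks are proton transfer, O-acylation and incomplete conversion at the secondary γ-carbanion. The fallback sets out from 16 and comes back at 19, using a neutral silyl dienol ether in place of the dianion. Ester 16 is silylated with TMSCl/Et3N to methyl 3-(trimethylsilyloxy)pent-2-enoate F3. F3 is deprotonated with LDA at −78 °C and silylated again to 1-methoxy-1,3-bis(trimethylsilyloxy)penta-1,3-diene F4. This Chan-type diene reacts at its terminal carbon with propanoyl chloride (CH2Cl2, −78 °C → rt, catalytic TMSOTf if needed) in a Mukaiyama-type Claisen condensation, and aqueous HCl work-up gives 19.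

Step 11 (fragment union). The risks are double alkylation of 15 at its second free ring carbon, transfer of the methylene unit between pyranones to give the bis-pyranonyl methane, and self-reaction of 22. The fallback sets out from 15 and comes back at 23 with the roles of the partners reversed. Ketone 15 is aminomethylated with aqueous formaldehyde and dimethylamine (1.0 eq each, EtOH, 0 °C → rt) to (2R)-1-{3-[(dimethylamino)methyl]-2,6-dihydroxy-4-methoxyphenyl}-2-methylbutan-1-one F5. Heating F5 with an excess of the cheap pyranone 20 (2–3 eq) in dioxane at 90 °C expels dimethylamine to give (2R)-1-(2-hydroxy-4-methoxy-5-methylidene-6-oxocyclohexa-1,3-dien-1-yl)-2-methylbutan-1-one F6 (an o-quinone methide, not isolated). Michael addition of C3 of 20 to F6 gives 23. The electrophile is now the mono-functionalised arene, so over-alkylation of the valuable chiral fragment is avoided.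

**Further compounds**
F1 | step 6 | (2R)-2-methylbutanoyl chloride | CC[C@@H](C)C(Cl)=O
F2 | step 6 | (2R)-2-methyl-1-(2,4,6-trihydroxyphenyl)butan-1-one | CC[C@@H](C)C(=O)c1c(O)cc(O)cc1O
F3 | step 8 | methyl 3-(trimethylsilyloxy)pent-2-enoate | CCC(O[Si](C)(C)C)=CC(=O)OC
F4 | step 8 | 1-methoxy-1,3-bis(trimethylsilyloxy)penta-1,3-diene | CC=C(O[Si](C)(C)C)C=C(OC)O[Si](C)(C)C
F5 | step 11 | (2R)-1-{3-[(dimethylamino)methyl]-2,6-dihydroxy-4-methoxyphenyl}-2-methylbutan-1-one | CC[C@@H](C)C(=O)c1c(O)cc(OC)c(CN(C)C)c1O
F6 | step 11 | (2R)-1-(2-hydroxy-4-methoxy-5-methylidene-6-oxocyclohexa-1,3-dien-1-yl)-2-methylbutan-1-one | CC[C@@H](C)C(=O)C1=C(O)C=C(OC)C(=C)C1=O
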